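**Retrosynthetic overview**

1. The target comes from a macrocyclic 6R alcohol that already holds all three rings, by Mitsunobu angeloylation (inversion at C6) and desilylation.
2. Key C6–C7 disconnection: the β-carbon of a butenolide (C7, by nature a Michael-acceptor carbon) is used as a nucleophile, a lactone homoenolate equivalent released from a 3-(bromomethyl)butenolide by CrCl2, and adds to the C6 enal carbon. This one step closes the ten-membered ring, sets C6 and C7 and creates the α-methylene lactone.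
3. The bromomethylbutenolide comes from a C8 allylic alcohol and 2-(bromomethyl)acrylic acid (esterification, ring-closing metathesis).
4. The 3(2H)-furanone comes from a γ-hydroxy ynone (gold cycloisomerisation), itself made from a Z vinyl iodide, CO and a terminal alkyne (carbonylative Sonogashira).
5. The alkyne diol comes from a silyl butynone and acrolein (boron aldol sets C8), then chelation-controlled MeMgBr addition (sets C10). Ring order: ring 1 furanone, ring 2 butenolide, ring 3 ten-membered carbocycle.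

Assumption: atom labels C1–C15 are the germacrane positions of the target (C1 ketone, C2=C3 furanone alkene, C3–O–C10 ether, C4=C5 bearing C15H2OH, C6 angelate carbon, C7/C8 lactone carbons, C9 CH2, C10 quaternary, C11=C13 methylene, C12 lactone carbonyl, C14 methyl); the target is 6S,7R,8S,10R with a 4Z ring alkene and a Z (angelate) ester.

**Route**

Step 1
Reactants: 1 4-(trimethylsilyl)but-3-yn-2-one; 2 acrolein
Product: 5 (5S)-5-hydroxy-1-(trimethylsilyl)hept-6-en-1-yn-3-one, via boron enolate 3 (not isolated), via boron aldolate 4 (not isolated)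
Conditions: (+)-Ipc2BCl, Et3N, Et2O, 0 °C; 2, −78 → −20 °C; H2O2, pH 7 buffer, MeOH
Reagents that add atoms: none
Why: Paterson boron aldol, in which the diisopinocampheylboron enolate of the methyl ketone adds to acrolein through a cyclic transition state and the Ipc ligands expose the si face of the aldehyde, setting C8 as S.

Step 2
Reactants: 5 (5S)-5-hydroxy-1-(trimethylsilyl)hept-6-en-1-yn-3-one
Product: 7 (3S,5R)-5-methylhept-1-en-6-yne-3,5-diol, via silylalkyne diol 6 (not isolated)
Conditions: MeMgBr (3 equiv), CH2Cl2/Et2O, −78 °C; then MeOH, K2CO3, rt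
Reagents that add atoms: methylmagnesium bromide (C[Mg]Br)
Why: Chelation-controlled Grignard 1,2-addition followed by protodesilylation, in which the magnesium alkoxide at C8 and the ketone form a six-membered chelate, methyl attacks axially so the alkynyl group ends equatorial and cis to the C8 vinyl group (1,3-syn diol, C10 R), and K2CO3/MeOH then removes the alkynyl silane.

Step 3
Reactants: 7 (3S,5R)-5-methylhept-1-en-6-yne-3,5-diol
Product: 8 (3R,5S)-3-methyl-5-[(triethylsilyl)oxy]hept-6-en-1-yn-3-ol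
Conditions: Et3SiCl, imidazole, CH2Cl2, 0 °C
Reagents that add atoms: chlorotriethylsilane (CC[Si](Cl)(CC)CC)
Why: Selective silylation of the secondary allylic hydroxyl over the hindered tertiary propargylic one, which keeps the C8 oxygen from adding to the later ynone while the C10 hydroxyl stays free for furanone formation.

Step 4
Reactants: 9 3,3-diethoxyprop-1-yne
Product: 11 4,4-diethoxybut-2-yn-1-ol, via lithium acetylide 10 (not isolated)
Conditions: n-BuLi, THF, −78 °C; (CH2O)n, −78 °C → rt; H2O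
Reagents that add atoms: formaldehyde, used as paraformaldehyde (C=O)
Why: Acetylide addition to formaldehyde (hydroxymethylation of a terminal alkyne) installs C15 with its oxygen.

Step 5
Reactants: 11 4,4-diethoxybut-2-yn-1-ol
Product: 13 (2Z)-4,4-diethoxy-2-iodobut-2-en-1-ol, via vinylstannane 12 (not isolated)
Conditions: Bu3SnH, [(C5Me5)RuCl]4 (1.25 mol %), CH2Cl2, rt; then I2, 0 °C
Reagents that add atoms: iodine (II)
Why: Hydroxyl-directed ruthenium-catalysed trans-hydrostannation puts tin on the alkyne carbon next to the CH2OH group with hydrogen added anti, and iododestannylation with retention gives the Z iodide in which iodine (the future C3 position) is cis to the acetal carbon C6.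

Step 6
Reactants: 13 (2Z)-4,4-diethoxy-2-iodobut-2-en-1-ol
Product: 14 tert-butyl{[(2Z)-4,4-diethoxy-2-iodobut-2-en-1-yl]oxy}dimethylsilane
Conditions: t-BuMe2SiCl, imidazole, CH2Cl2, rt
Reagents that add atoms: tert-butyldimethylsilyl chloride (CC(C)(C)[Si](C)(C)Cl)
Why: Silyl ether formation protects the C15 hydroxyl until the last step.

Step 7
Reactants: 8 (3R,5S)-3-methyl-5-[(triethylsilyl)oxy]hept-6-en-1-yn-3-ol; 14 tert-butyl{[(2Z)-4,4-diethoxy-2-iodobut-2-en-1-yl]oxy}dimethylsilane
Product: 15 (2Z,7R,9S)-3-{[(tert-butyldimethylsilyl)oxy]methyl}-1,1-diethoxy-7-hydroxy-7-methyl-9-[(triethylsilyl)oxy]undeca-2,10-dien-5-yn-4-one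
Conditions: CO (1 atm), PdCl2(PPh3)2 (5 mol %), CuI (2 mol %), Et3N, THF, rt
Reagents that add atoms: carbon monoxide ([C-]#[O+])
Why: Carbonylative Sonogashira coupling, in which oxidative addition of the vinyl iodide to zerovalent palladium, CO insertion and alkynylation of the acylpalladium join both fragments through the new C3 carbonyl with retention of the Z alkene.

Step 8
Reactants: 15 (2Z,7R,9S)-3-{[(tert-butyldimethylsilyl)oxy]methyl}-1,1-diethoxy-7-hydroxy-7-methyl-9-[(triethylsilyl)oxy]undeca-2,10-dien-5-yn-4-one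
Product: 17 (2Z)-4-{[tert-butyl(dimethyl)silyl]oxy}-3-{(5R)-5-[(2S)-2-hydroxybut-3-en-1-yl]-5-methyl-4-oxo-4,5-dihydrofuran-2-yl}but-2-enal, via furanone acetal 16 (not isolated)
Conditions: Ph3PAuCl/AgOSO2CF3 (2 mol %), toluene, rt; then AcOH/THF/H2O (3:1:1), rt
Reagents that add atoms: water (O)
Why: Gold-catalysed cycloisomerisation of a γ-hydroxy ynone (conjugate hydration at C1, then cyclodehydration of the C10 hydroxyl onto C3) gives the 3(2H)-furanone without touching C10, and mild aqueous acid then hydrolyses the allylic acetal to the Z enal and removes the triethylsilyl ether.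

Step 9
Reactants: 17 (2Z)-4-{[tert-butyl(dimethyl)silyl]oxy}-3-{(5R)-5-[(2S)-2-hydroxybut-3-en-1-yl]-5-methyl-4-oxo-4,5-dihydrofuran-2-yl}but-2-enal; 18 2-(bromomethyl)prop-2-enoic acid
Product: 19 (2S)-1-{(2R)-5-[(2Z)-1-{[tert-butyl(dimethyl)silyl]oxy}-4-oxobut-2-en-2-yl]-2-methyl-3-oxo-2,3-dihydrofuran-2-yl}but-3-en-2-yl 2-(bromomethyl)prop-2-enoate
Conditions: DCC, DMAP (5 mol %), CH2Cl2, 0 °C
Reagents that add atoms: none
Why: Steglich esterification of the only free hydroxyl (C8, retention) attaches the acid that carries the future C11, C12 and C13.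

Step 10
Reactants: 19 (2S)-1-{(2R)-5-[(2Z)-1-{[tert-butyl(dimethyl)silyl]oxy}-4-oxobut-2-en-2-yl]-2-methyl-3-oxo-2,3-dihydrofuran-2-yl}but-3-en-2-yl 2-(bromomethyl)prop-2-enoate
Product: 20 (2Z)-3-[(5R)-5-{[(2S)-4-(bromomethyl)-5-oxo-2,5-dihydrofuran-2-yl]methyl}-5-methyl-4-oxo-4,5-dihydrofuran-2-yl]-4-{[tert-butyl(dimethyl)silyl]oxy}but-2-enal
Conditions: second-generation Grubbs catalyst (10 mol %), toluene (5 mM), 80 °C
Reagents that add atoms: none
Why: Ring-closing metathesis between the C7 vinyl group and the 1,1-disubstituted acrylate expels ethene and forms the butenolide (C7=C11) with the allylic bromide on C13, leaving C8 untouched.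

Step 11 (key step)
Reactants: 20 (2Z)-3-[(5R)-5-{[(2S)-4-(bromomethyl)-5-oxo-2,5-dihydrofuran-2-yl]methyl}-5-methyl-4-oxo-4,5-dihydrofuran-2-yl]-4-{[tert-butyl(dimethyl)silyl]oxy}but-2-enal
Product: 22 macrocyclic 6R alcohol (15-O-TBS-6-O-deangeloyl-6-epi target), via allylchromium dichloride 21 (not isolated)
Conditions: CrCl2 (10 equiv), THF/DMF (4:1), rt, 20 added over 10 h (final 2 mM); H2O
Reagents that add atoms: none
Why: Nozaki–Hiyama-type Barbier allylation used with reversed polarity, in which CrCl2 turns the allylic bromide into an allylchromium species whose nucleophilic terminus is the butenolide β-carbon C7 (a lactone homoenolate equivalent), so that two natively electrophilic carbons, C7 and the aldehyde carbon C6, are joined; bond formation on the butenolide face opposite C9 gives the trans-fused lactone (C7), the ring-locked allyl geometry in a chair transition state with the enal residue equatorial gives the 6,7-anti alcohol (C6 R), and the allylic transposition creates the exocyclic methylene.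

Step 12
Reactants: 22 macrocyclic 6R alcohol (15-O-TBS-6-O-deangeloyl-6-epi target); 23 angelic acid [(2Z)-2-methylbut-2-enoic acid]
Product: 24 15-O-(tert-butyldimethylsilyl) ether of the target (6S angelate)
Conditions: PPh3, DIAD, toluene, 0 °C → rt
Reagents that add atoms: none
Why: Mitsunobu esterification, in which the C6 hydroxyl is activated as an alkoxyphosphonium ion and displaced by angelate in an SN2 reaction with inversion, giving the 6S ester without exposing the Z-configured acid to base.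

Step 13
Reactants: 24 15-O-(tert-butyldimethylsilyl) ether of the target (6S angelate)
Product: 25 CNP0176514.1 (6S,7R,8S,10R)
Conditions: HF·pyridine, THF/pyridine, 0 °C → rt
Reagents that add atoms: none
Why: Fluoride-mediated cleavage of the primary silyl ether under buffered conditions that leave the angelate, the methylene lactone and the furanone intact.

**Compound list**

1 | 4-(trimethylsilyl)but-3-yn-2-one | CC(=O)C#C[Si](C)(C)C | starting material
2 | acrolein (prop-2-enal) | C=CC=O | starting material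
3 | diisopinocampheylboron enolate of 1 | C=C(OB([C@H]1C[C@H]2C[C@H](C2(C)C)[C@@H]1C)[C@H]1C[C@H]2C[C@H](C2(C)C)[C@@H]1C)C#C[Si](C)(C)C | intermediate
4 | diisopinocampheylboron aldolate of 5 (C8 S) | C=C[C@@H](OB([C@H]1C[C@H]2C[C@H](C2(C)C)[C@@H]1C)[C@H]1C[C@H]2C[C@H](C2(C)C)[C@@H]1C)CC(=O)C#C[Si](C)(C)C | intermediate
5 | (5S)-5-hydroxy-1-(trimethylsilyl)hept-6-en-1-yn-3-one | C=C[C@@H](O)CC(=O)C#C[Si](C)(C)C | intermediate
6 | (3S,5R)-5-methyl-7-(trimethylsilyl)hept-1-en-6-yne-3,5-diol | C=C[C@@H](O)C[C@@](C)(O)C#C[Si](C)(C)C | intermediate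
7 | (3S,5R)-5-methylhept-1-en-6-yne-3,5-diol | C=C[C@@H](O)C[C@@](C)(O)C#C | intermediate
8 | (3R,5S)-3-methyl-5-[(triethylsilyl)oxy]hept-6-en-1-yn-3-ol | C=C[C@@H](O[Si](CC)(CC)CC)C[C@@](C)(O)C#C | intermediate
9 | 3,3-diethoxyprop-1-yne | CCOC(OCC)C#C | starting material
10 | (3,3-diethoxyprop-1-yn-1-yl)lithium | CCOC(OCC)C#C[Li] | intermediate
11 | 4,4-diethoxybut-2-yn-1-ol | CCOC(OCC)C#CCO | intermediate
12 | (2Z)-4,4-diethoxy-2-(tributylstannyl)but-2-en-1-ol | CCOC(OCC)/C=C(\[Sn](CCCC)(CCCC)CCCC)CO | intermediate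
13 | (2Z)-4,4-diethoxy-2-iodobut-2-en-1-ol | CCOC(OCC)/C=C(\I)CO | intermediate
14 | tert-butyl{[(2Z)-4,4-diethoxy-2-iodobut-2-en-1-yl]oxy}dimethylsilane | CCOC(OCC)/C=C(\I)CO[Si](C)(C)C(C)(C)C | intermediate
15 | (2Z,7R,9S)-3-{[(tert-butyldimethylsilyl)oxy]methyl}-1,1-diethoxy-7-hydroxy-7-methyl-9-[(triethylsilyl)oxy]undeca-2,10-dien-5-yn-4-one | C=C[C@@H](O[Si](CC)(CC)CC)C[C@@](C)(O)C#CC(=O)/C(CO[Si](C)(C)C(C)(C)C)=C\C(OCC)OCC | intermediate
16 | (2R)-5-[(2Z)-1-{[tert-butyl(dimethyl)silyl]oxy}-4,4-diethoxybut-2-en-2-yl]-2-methyl-2-{(2S)-2-[(triethylsilyl)oxy]but-3-en-1-yl}furan-3(2H)-one | C=C[C@@H](O[Si](CC)(CC)CC)C[C@@]1(C)OC(=CC1=O)/C(CO[Si](C)(C)C(C)(C)C)=C\C(OCC)OCC | intermediate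
17 | (2Z)-4-{[tert-butyl(dimethyl)silyl]oxy}-3-{(5R)-5-[(2S)-2-hydroxybut-3-en-1-yl]-5-methyl-4-oxo-4,5-dihydrofuran-2-yl}but-2-enal | C=C[C@@H](O)C[C@@]1(C)OC(=CC1=O)/C(CO[Si](C)(C)C(C)(C)C)=C\C=O | intermediate
18 | 2-(bromomethyl)prop-2-enoic acid | C=C(CBr)C(=O)O | starting material
19 | (2S)-1-{(2R)-5-[(2Z)-1-{[tert-butyl(dimethyl)silyl]oxy}-4-oxobut-2-en-2-yl]-2-methyl-3-oxo-2,3-dihydrofuran-2-yl}but-3-en-2-yl 2-(bromomethyl)prop-2-enoate | C=C[C@@H](OC(=O)C(=C)CBr)C[C@@]1(C)OC(=CC1=O)/C(CO[Si](C)(C)C(C)(C)C)=C\C=O | intermediate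
20 | (2Z)-3-[(5R)-5-{[(2S)-4-(bromomethyl)-5-oxo-2,5-dihydrofuran-2-yl]methyl}-5-methyl-4-oxo-4,5-dihydrofuran-2-yl]-4-{[tert-butyl(dimethyl)silyl]oxy}but-2-enal | O=C1O[C@@H](C[C@@]2(C)OC(=CC2=O)/C(CO[Si](C)(C)C(C)(C)C)=C\C=O)C=C1CBr | intermediate
21 | allylchromium dichloride of 20 (CrCl2 in place of Br on C13) | O=C1O[C@@H](C[C@@]2(C)OC(=CC2=O)/C(CO[Si](C)(C)C(C)(C)C)=C\C=O)C=C1C[Cr](Cl)Cl | intermediate
22 | macrocyclic 6R alcohol: target skeleton with free 6-OH epimeric to the target at C6 only, 15-O-TBS, trans-fused methylene lactone (CIP 6R,7S,8S,10R; C7 has the target's spatial arrangement) | C=C1C(=O)O[C@H]2C[C@@]3(C)OC(=CC3=O)/C(CO[Si](C)(C)C(C)(C)C)=C\[C@@H](O)[C@H]12 | intermediate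
23 | angelic acid, (2Z)-2-methylbut-2-enoic acid | C/C=C(/C)C(=O)O | starting material
24 | 15-O-(tert-butyldimethylsilyl) ether of the target (6S,7R,8S,10R) | C=C1C(=O)O[C@H]2C[C@@]3(C)OC(=CC3=O)/C(CO[Si](C)(C)C(C)(C)C)=C\[C@H](OC(=O)/C(C)=C\C)[C@H]12 | intermediate
25 | CNP0176514.1 (6S,7R,8S,10R) | C=C1C(=O)O[C@H]2C[C@@]3(C)OC(=CC3=O)/C(CO)=C\[C@H](OC(=O)/C(C)=C\C)[C@H]12 | target

**Totals**

Total step count: 13. Longest linear sequence: 10 steps (1 → 25 through steps 1, 2, 3, 7–13; the branch from 9 through steps 4–6 and 7–13 is equally long).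

**Three steps most likely to fail, each with a fallback**

Step 11 (macrocyclisation). The ten-membered ring may close in low yield, with cis ring fusion or with the other C6 configuration, because the tether and not only the chair model decides the outcome. Fallback: setting out from 20, palladium-catalysed borylation with bis(pinacolato)diboron (tris(dibenzylideneacetone)dipalladium, THF) would give the isolable allylboronate F1. Heating F1 at high dilution (toluene, 80 °C, or catalytic Sc(OSO2CF3)3) would close the ring by a metal-reductant-free intramolecular allylboration through the same chair-type transition state, and aqueous work-up would come back to the route at 22.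

Step 12 (Mitsunobu angeloylation). A hindered, allylic, macrocyclic alcohol may give SN2′ products or elimination, and the phosphine can isomerise angelate to tiglate. Fallback: setting out from 22, Dess–Martin oxidation would give the C6 ketone F2. Corey–Bakshi–Shibata reduction (oxazaborolidine antipode chosen for the 6S carbinol, BH3·SMe2) would give the 6S alcohol F3. Yamaguchi esterification of F3 with 23 (2,4,6-trichlorobenzoyl chloride, Et3N, DMAP), which retains configuration, would come back to the route at 24.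

Step 10 (ring-closing metathesis). The allylic bromide may poison or isomerise the ruthenium carbene, and the electron-poor 1,1-disubstituted alkene is a slow partner. Fallback: setting out from 17, esterification with 2-(acetoxymethyl)prop-2-enoic acid (DCC, DMAP) would give the acetoxymethyl acrylate F4, and ring-closing metathesis would give the 3-(acetoxymethyl)butenolide F5, which carries no halide. Pd(PPh3)4 with InI at high dilution would then ionise the allylic acetate to a π-allylpalladium complex and reduce it to a nucleophilic allylindium species that adds through C7 to the C6 aldehyde, coming back to the route at 22 and bypassing 20.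

**Further compounds**

F1 | step 11 | (2Z)-4-{[tert-butyl(dimethyl)silyl]oxy}-3-[(5R)-5-methyl-4-oxo-5-({(2S)-5-oxo-4-[(4,4,5,5-tetramethyl-1,3,2-dioxaborolan-2-yl)methyl]-2,5-dihydrofuran-2-yl}methyl)-4,5-dihydrofuran-2-yl]but-2-enal | O=C1O[C@@H](C[C@@]2(C)OC(=CC2=O)/C(CO[Si](C)(C)C(C)(C)C)=C\C=O)C=C1CB1OC(C)(C)C(C)(C)O1
F2 | step 12 | C6 ketone of 22 (15-O-TBS, 7R,8S,10R) | C=C1C(=O)O[C@H]2C[C@@]3(C)OC(=CC3=O)/C(CO[Si](C)(C)C(C)(C)C)=C\C(=O)[C@H]12
F3 | step 12 | macrocyclic 6S alcohol (C6 epimer of 22, 15-O-TBS) | C=C1C(=O)O[C@H]2C[C@@]3(C)OC(=CC3=O)/C(CO[Si](C)(C)C(C)(C)C)=C\[C@H](O)[C@H]12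
F4 | step 10 | (2S)-1-{(2R)-5-[(2Z)-1-{[tert-butyl(dimethyl)silyl]oxy}-4-oxobut-2-en-2-yl]-2-methyl-3-oxo-2,3-dihydrofuran-2-yl}but-3-en-2-yl 2-(acetoxymethyl)prop-2-enoate | C=C[C@@H](OC(=O)C(=C)COC(C)=O)C[C@@]1(C)OC(=CC1=O)/C(CO[Si](C)(C)C(C)(C)C)=C\C=O
F5 | step 10 | {(5S)-5-({(2R)-5-[(2Z)-1-{[tert-butyl(dimethyl)silyl]oxy}-4-oxobut-2-en-2-yl]-2-methyl-3-oxo-2,3-dihydrofuran-2-yl}methyl)-2-oxo-2,5-dihydrofuran-3-yl}methyl acetate | O=C1O[C@@H](C[C@@]2(C)OC(=CC2=O)/C(CO[Si](C)(C)C(C)(C)C)=C\C=O)C=C1COC(C)=O
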